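**Plan**

1. Retrosynthesis (germacranolide numbering: C1 hemiketal carbon, C4 methyl-bearing ether carbon, C5=C6 enol-lactone alkene, C7/C11/C12 butenolide, C8 acyloxy carbon, C10 methyl-bearing CH). After the side-chain silyl ether, the oxolane O–C1 bond and the C5=C6 double bond are exchanged for an O–O bond and a transannular C1–C6 bond. This gives the saturated 1,4-endoperoxide (a 1,2-dioxane across C1/C4) of a cadinane-type 6-6-5 tricycle.
2. The peroxide is cut to a ring A 1,3-diene and O2. Ring A is cut at C3=C4 (metathesis) and at C1–C2 and C5–C6 (two allyl-type Grignard additions). The butenolide goes back to a furan, ring B to a furan acylation (C1–C6), and C8–C9 to a Stetter union of a furan aldehyde with methyl acrylate.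
3. Forward order: 3,4-disubstituted furan, then ring B fused to the furan, then furan oxidised to the butenolide with C6 made quaternary, then ring A, then the endoperoxide. One iron-triggered event then opens ring B to the ten-membered ring, creates C5=C6 and contracts the dioxane to the hemiketal oxolane; a desilylation ends the route.
4. The event is possible because C6 is both the γ-carbon of the butenolide (ring C) and the neighbour of C1, so a C1 alkoxy radical cleaves C1–C6 to a stabilised 2-oxofuranyl radical. C1 and C4 are the 1,4-termini of ring A, so the peroxide already holds both hemiketal oxygens on one face.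
5. Stereochemistry: C8 by catalytic asymmetric transfer hydrogenation; C10 relayed from C8 by trans alkylation of a lactone; C1 and C6 are temporary centres relayed from C10; C4 from singlet oxygen adding anti to the C10 methyl; C1 is re-created by C4 through the bridge; the side-chain (E)-alkene from a Wittig reaction.

Key step: step 19

TBDPS = tert-butyldiphenylsilyl, TBS = tert-butyldimethylsilyl.

**Route**

Step 1
Reactants: 1 furan-3,4-diyldimethanol
Product: 2 [4-(TBDPS-oxymethyl)furan-3-yl]methanol
Conditions: NaH (1.0 equiv), THF, 0 °C; then TBDPSCl (1.0 equiv), 0 °C to rt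
Reagents that add atoms: tert-butyl(chloro)diphenylsilane, CC(C)(C)[Si](Cl)(c1ccccc1)c1ccccc1
Why: O-silylation of the monosodium alkoxide of a symmetrical diol should stop at the mono ether; no stereocentre is involved.

Step 2
Reactants: 2 [4-(TBDPS-oxymethyl)furan-3-yl]methanol
Product: 3 4-(TBDPS-oxymethyl)furan-3-carbaldehyde
Conditions: activated MnO2, CH2Cl2, rt
Reagents that add atoms: none
Why: MnO2 oxidation of a heteroaryl carbinol (benzylic-type alcohol) should give the aldehyde without touching the furan or the silyl ether.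

Step 3
Reactants: 3 4-(TBDPS-oxymethyl)furan-3-carbaldehyde; 4 methyl acrylate
Product: 5 methyl 4-[4-(TBDPS-oxymethyl)furan-3-yl]-4-oxobutanoate
Conditions: 3-benzyl-5-(2-hydroxyethyl)-4-methylthiazolium chloride (0.2 equiv), Et3N, 1,4-dioxane, 80 °C
Reagents that add atoms: none
Why: Stetter reaction: the carbene-derived acyl anion equivalent of the heteroaryl aldehyde should add 1,4 to the acrylate and form the C8–C9 bond.

Step 4
Reactants: 5 methyl 4-[4-(TBDPS-oxymethyl)furan-3-yl]-4-oxobutanoate
Product: 7 (5S)-5-[4-(TBDPS-oxymethyl)furan-3-yl]oxolan-2-one, via hydroxy ester 6 (not isolated)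
Conditions: RuCl[(S,S)-TsDPEN](p-cymene) (1 mol %), HCO2H/Et3N (5:2), DMF, 40 °C; then PPTS (cat.), toluene, 60 °C
Reagents that add atoms: none
Why: Noyori asymmetric transfer hydrogenation of the aryl alkyl ketone should give the (S)-carbinol (C8) with the (S,S)-ligand, and the γ-hydroxy ester lactonises.

Step 5
Reactants: 7 (5S)-5-[4-(TBDPS-oxymethyl)furan-3-yl]oxolan-2-one
Product: 8 (3R,5S)-3-methyl-5-[4-(TBDPS-oxymethyl)furan-3-yl]oxolan-2-one
Conditions: LDA (1.1 equiv), THF, −78 °C; then MeI, −78 to −40 °C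
Reagents that add atoms: iodomethane, CI
Why: Alkylation of the lactone enolate should occur anti to the γ-furyl group, giving the trans lactone and relaying C8 to C10.

Step 6
Reactants: 8 (3R,5S)-3-methyl-5-[4-(TBDPS-oxymethyl)furan-3-yl]oxolan-2-one
Product: 11 (2R,4S)-2-methyl-4-(TBS-oxy)-4-[4-(TBDPS-oxymethyl)furan-3-yl]butanoic acid, via potassium hydroxy carboxylate 9 (not isolated), via silyl ether silyl ester 10 (not isolated)
Conditions: KOH (1.05 equiv), THF/H2O, rt; evaporate; TBSCl (2.5 equiv), imidazole, DMF, rt; then K2CO3 (0.2 equiv), MeOH, rt; pH 5 work-up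
Reagents that add atoms: potassium hydroxide, [K+].[OH-]; tert-butyl(chloro)dimethylsilane, CC(C)(C)[Si](C)(C)Cl
Why: Saponification, bis-silylation of the hydroxy carboxylate and selective methanolysis of the labile silyl ester should give the protected acid without relactonisation; both stereocentres are untouched.

Step 7
Reactants: 11 (2R,4S)-2-methyl-4-(TBS-oxy)-4-[4-(TBDPS-oxymethyl)furan-3-yl]butanoic acid
Product: 13 (4S,6R)-6-methyl-4-(TBS-oxy)-3-(TBDPS-oxymethyl)-5,6-dihydro-1-benzofuran-7(4H)-one, via mixed anhydride 12 (not isolated)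
Conditions: (CF3CO)2O (1.2 equiv), CH2Cl2, 0 °C; aqueous NaHCO3 quench
Reagents that add atoms: none
Why: Intramolecular Friedel–Crafts acylation of the electron-rich furan by the mixed anhydride can only reach the α-position next to the side chain (C6), closing ring B as a 2-acylfuran.

Step 8
Reactants: 13 (4S,6R)-6-methyl-4-(TBS-oxy)-3-(TBDPS-oxymethyl)-5,6-dihydro-1-benzofuran-7(4H)-one; 14 allylmagnesium bromide
Product: 15 (4S,6R,7R)-7-allyl-6-methyl-4-(TBS-oxy)-3-(TBDPS-oxymethyl)-4,5,6,7-tetrahydro-1-benzofuran-7-ol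
Conditions: allylmagnesium bromide (1.3 equiv), THF, −78 °C; aqueous NH4Cl
Reagents that add atoms: none
Why: Grignard 1,2-addition to the aryl ketone should occur anti to the adjacent C10 methyl (equatorial attack on the half-chair), placing the C1 hydroxyl cis to the methyl and the C8 silyloxy group.

Step 9
Reactants: 15 (4S,6R,7R)-7-allyl-6-methyl-4-(TBS-oxy)-3-(TBDPS-oxymethyl)-4,5,6,7-tetrahydro-1-benzofuran-7-ol
Product: 17 (4S,6R,7R)-7-allyl-7,7a-dihydroxy-6-methyl-4-(TBS-oxy)-3-(TBDPS-oxymethyl)-5,6,7,7a-tetrahydro-1-benzofuran-2(4H)-one (both 7a epimers), via furan endoperoxide 16 (not isolated)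
Conditions: O2, visible light, tetraphenylporphyrin (cat.), iPr2NEt (2 equiv), CH2Cl2, −78 to 0 °C
Reagents that add atoms: dioxygen, O=O
Why: [4+2] addition of singlet oxygen across the furan and base-induced Kornblum–DeLaMare cleavage at the only α-hydrogen (C12) should give the γ-hydroxybutenolide with the carbonyl at C12 and the hemiketal at C6.

Step 10
Reactants: 17 γ-hydroxybutenolide; 18 2-methylallylmagnesium chloride
Product: 20 (4S,6R,7R,7aS)-7-allyl-7-hydroxy-6-methyl-7a-(2-methylallyl)-4-(TBS-oxy)-3-(TBDPS-oxymethyl)-5,6,7,7a-tetrahydro-1-benzofuran-2(4H)-one, via hydroxy acid magnesium salt 19 (not isolated)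
Conditions: 2-methylallylmagnesium chloride (4 equiv), THF, −78 to 0 °C; then 1 M HCl to pH 3, rt
Reagents that add atoms: none
Why: The Grignard reagent opens the pseudo-acid to the keto carboxylate and should add to the C6 ketone anti to the axial C1 magnesium alkoxide (polar Felkin–Anh control), so that the two allyl-type arms are cis; acidification lactonises the (Z)-hydroxy acid.

Step 11
Reactants: 20 allyl/methallyl butenolide
Product: 21 tricyclic lactone alcohol (ring A cyclohexene C3=C4)
Conditions: second-generation Grubbs catalyst RuCl2(=CHPh)(H2IMes)(PCy3) (5 mol %), CH2Cl2, 40 °C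
Reagents that add atoms: none
Why: Ring-closing metathesis of the cis-disposed allyl and 2-methylallyl groups should close the six-membered ring A with the trisubstituted C3=C4 alkene.

Step 12
Reactants: 21 tricyclic lactone alcohol
Product: 22 ring A 1,3-diene (C1=C2, C3=C4)
Conditions: Burgess reagent (methyl N-(triethylammoniosulfonyl)carbamate), toluene, 50 °C
Reagents that add atoms: none
Why: Burgess syn-elimination of the sulfamate: only the allylic C2 hydrogens are syn to the C1 oxygen (the C10 hydrogen is anti, C6 has none), so the conjugated diene should form and the temporary C1 centre is erased.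

Step 13
Reactants: 22 ring A 1,3-diene
Product: 24 saturated 1,4-endoperoxide bis-silyl ether, via unsaturated endoperoxide 23 (not isolated)
Conditions: O2, visible light, tetraphenylporphyrin (cat.), CH2Cl2, −78 °C; then KO2CN=NCO2K, AcOH, CH2Cl2/MeOH, −78 to 0 °C
Reagents that add atoms: dioxygen, O=O
Why: [4+2] cycloaddition of singlet oxygen to the 1,4-dialkylcyclohexa-1,3-diene (as α-terpinene gives ascaridole) should occur anti to the pseudo-axial C10 methyl and the C6–O bond (the sense seen with the angular methyl of steroidal 5,7-dienes), which sets C4, and diimide then saturates the strained C2=C3 bond without cleaving O–O.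

Step 14
Reactants: 24 saturated 1,4-endoperoxide bis-silyl ether
Product: 25 endoperoxide diol (C8–OH, C13–OH)
Conditions: HF·pyridine, pyridine, THF, 0 °C to rt
Reagents that add atoms: none
Why: Fluoride-mediated cleavage of both silyl ethers under buffered acidic conditions should leave the fully substituted peroxide (no α-hydrogen) and the butenolide intact.

Step 15
Reactants: 25 endoperoxide diol
Product: 26 endoperoxide 13-acetate (C8–OH free)
Conditions: Ac2O (1.1 equiv), 2,4,6-collidine, CH2Cl2, −20 °C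
Reagents that add atoms: acetic anhydride, CC(=O)OC(C)=O
Why: Acylation should be selective for the primary allylic hydroxyl over the hindered secondary C8 hydroxyl.

Step 16
Reactants: 27 (TBS-oxy)acetaldehyde; 28 ethyl 2-(triphenyl-λ5-phosphanylidene)propanoate
Product: 29 ethyl (2E)-2-methyl-4-(TBS-oxy)but-2-enoate
Conditions: CH2Cl2, rt
Reagents that add atoms: none
Why: Wittig olefination with the stabilised ylide should give the (E)-trisubstituted enoate.

Step 17
Reactants: 29 ethyl (2E)-2-methyl-4-(TBS-oxy)but-2-enoate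
Product: 30 (2E)-2-methyl-4-(TBS-oxy)but-2-enoic acid
Conditions: LiOH, THF/H2O, rt; 1 M HCl to pH 4
Reagents that add atoms: lithium hydroxide, [Li+].[OH-]
Why: Saponification of the ethyl ester should leave the primary silyl ether and the alkene geometry unchanged.

Step 18
Reactants: 26 endoperoxide 13-acetate; 30 (2E)-2-methyl-4-(TBS-oxy)but-2-enoic acid
Product: 31 endoperoxide 13-acetate 8-[(2E)-2-methyl-4-(TBS-oxy)but-2-enoate]
Conditions: DCC, DMAP (cat.), CH2Cl2, 0 °C to rt
Reagents that add atoms: none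
Why: Steglich esterification acylates the only free hydroxyl (C8) with retention of configuration.

Step 19
Reactants: 31 endoperoxide diester
Product: 33 side-chain O-TBS ether of the target, via keto alcohol 32 (not isolated)
Conditions: FeSO4·7H2O (0.3 equiv), Cu(OAc)2 (0.3 equiv), degassed MeCN/H2O (9:1), 0 °C to rt
Reagents that add atoms: none
Why: Proposed new method: divalent iron is expected to cleave the O–O bond by inner-sphere electron transfer at the less hindered oxygen on C4, leaving the alkoxy radical on the C1 oxygen, whose β-scission of the C1–C6 bond is driven by formation of the C1 ketone and of a captodative 2-oxofuranyl (acyloxy-allyl) radical at C6; divalent copper then oxidises this radical and loss of a C5 proton gives the C5=C6 enol lactone, while the iron alkoxide on C4 is protonated (keto alcohol 32) and adds to the C1 ketone, both metals returning to their starting oxidation states. The closest known reaction type is the iron/copper-mediated alkoxy-radical fragmentation of peroxides used for ring expansion with alkene formation, together with the ferrous-ion cleavage of ascaridole-type endoperoxides. Ring B is opened to the ten-membered ring by the β-scission, and the oxolane closes by 5-exo-trig addition of the C4 hydroxyl to the C1 carbonyl, so the 1,2-dioxane contracts to the oxolane and one peroxide oxygen ends as the hemiketal hydroxyl. C4 keeps the configuration set in step 13 and fixes C1, because the one-atom bridge can only span the ring on the face that carries the C4 oxygen; C8 and C10 are untouched and the temporary centre C6 is erased. The step needs the radical on the C1 oxygen and not on the C4 oxygen, which the crowded surroundings of C1 (quaternary C6 and C10) and the much greater stability of the C6 radical should secure, and it needs the ring-cis geometry at C5=C6, which the planar butenolide and the transannular bridge impose.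

Step 20
Reactants: 33 side-chain O-TBS ether of the target
Product: 34 target CNP0154520.2
Conditions: HF·pyridine, pyridine, THF, 0 °C
Reagents that add atoms: none
Why: Buffered fluoride desilylation of the primary allylic silyl ether in a non-nucleophilic solvent should spare the allylic acetate, the hemiketal and the enol lactone.

**Compound list**

1 | furan-3,4-diyldimethanol | OCc1cocc1CO | starting material
2 | [4-(TBDPS-oxymethyl)furan-3-yl]methanol | OCc1cocc1CO[Si](c1ccccc1)(c1ccccc1)C(C)(C)C | intermediate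
3 | 4-(TBDPS-oxymethyl)furan-3-carbaldehyde | O=Cc1cocc1CO[Si](c1ccccc1)(c1ccccc1)C(C)(C)C | intermediate
4 | methyl acrylate | C=CC(=O)OC | starting material
5 | methyl 4-[4-(TBDPS-oxymethyl)furan-3-yl]-4-oxobutanoate | COC(=O)CCC(=O)c1cocc1CO[Si](c1ccccc1)(c1ccccc1)C(C)(C)C | intermediate
6 | methyl (4S)-4-hydroxy-4-[4-(TBDPS-oxymethyl)furan-3-yl]butanoate (not isolated) | COC(=O)CC[C@H](O)c1cocc1CO[Si](c1ccccc1)(c1ccccc1)C(C)(C)C | intermediate
7 | (5S)-5-[4-(TBDPS-oxymethyl)furan-3-yl]oxolan-2-one | O=C1CC[C@H](O1)c1cocc1CO[Si](c1ccccc1)(c1ccccc1)C(C)(C)C | intermediate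
8 | (3R,5S)-3-methyl-5-[4-(TBDPS-oxymethyl)furan-3-yl]oxolan-2-one (trans) | O=C1[C@H](C)C[C@H](O1)c1cocc1CO[Si](c1ccccc1)(c1ccccc1)C(C)(C)C | intermediate
9 | potassium (2R,4S)-4-hydroxy-2-methyl-4-[4-(TBDPS-oxymethyl)furan-3-yl]butanoate (not isolated) | [K+].[O-]C(=O)[C@H](C)C[C@H](O)c1cocc1CO[Si](c1ccccc1)(c1ccccc1)C(C)(C)C | intermediate
10 | TBS (2R,4S)-2-methyl-4-(TBS-oxy)-4-[4-(TBDPS-oxymethyl)furan-3-yl]butanoate (not isolated) | CC(C)(C)[Si](C)(C)OC(=O)[C@H](C)C[C@H](O[Si](C)(C)C(C)(C)C)c1cocc1CO[Si](c1ccccc1)(c1ccccc1)C(C)(C)C | intermediate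
11 | (2R,4S)-2-methyl-4-(TBS-oxy)-4-[4-(TBDPS-oxymethyl)furan-3-yl]butanoic acid | OC(=O)[C@H](C)C[C@H](O[Si](C)(C)C(C)(C)C)c1cocc1CO[Si](c1ccccc1)(c1ccccc1)C(C)(C)C | intermediate
12 | mixed anhydride of 11 and trifluoroacetic acid (not isolated) | FC(F)(F)C(=O)OC(=O)[C@H](C)C[C@H](O[Si](C)(C)C(C)(C)C)c1cocc1CO[Si](c1ccccc1)(c1ccccc1)C(C)(C)C | intermediate
13 | (4S,6R)-6-methyl-4-(TBS-oxy)-3-(TBDPS-oxymethyl)-5,6-dihydro-1-benzofuran-7(4H)-one (C8 silyloxy and C10 methyl cis) | O=C1[C@H](C)C[C@H](O[Si](C)(C)C(C)(C)C)c2c(CO[Si](c3ccccc3)(c3ccccc3)C(C)(C)C)coc12 | intermediate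
14 | allylmagnesium bromide | C=CC[Mg]Br | starting material
15 | (4S,6R,7R)-7-allyl-6-methyl-4-(TBS-oxy)-3-(TBDPS-oxymethyl)-4,5,6,7-tetrahydro-1-benzofuran-7-ol (C1 hydroxyl cis to C10 methyl and C8 silyloxy) | C=CC[C@@]1(O)[C@H](C)C[C@H](O[Si](C)(C)C(C)(C)C)c2c(CO[Si](c3ccccc3)(c3ccccc3)C(C)(C)C)coc12 | intermediate
16 | 2,5-endoperoxide of furan 15 (2,3,7-trioxabicyclo[2.2.1]hept-5-ene; not isolated) | C=CC[C@@]1(O)[C@H](C)C[C@H](O[Si](C)(C)C(C)(C)C)C2=C(CO[Si](c3ccccc3)(c3ccccc3)C(C)(C)C)C3OOC12O3 | intermediate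
17 | (4S,6R,7R)-7-allyl-7,7a-dihydroxy-6-methyl-4-(TBS-oxy)-3-(TBDPS-oxymethyl)-5,6,7,7a-tetrahydro-1-benzofuran-2(4H)-one (γ-hydroxybutenolide, both 7a epimers) | C=CC[C@@]1(O)[C@H](C)C[C@H](O[Si](C)(C)C(C)(C)C)C2=C(CO[Si](c3ccccc3)(c3ccccc3)C(C)(C)C)C(=O)OC12O | intermediate
18 | 2-methylallylmagnesium chloride | CC(=C)C[Mg]Cl | starting material
19 | (Z)-hydroxy acid from addition at C6, formed as its magnesium salt (acid cis to C6; C1 and C6 hydroxyls cis; not isolated) | C=CC[C@@]1(O)[C@H](C)C[C@H](O[Si](C)(C)C(C)(C)C)/C(=C(\CO[Si](c2ccccc2)(c2ccccc2)C(C)(C)C)C(O)=O)[C@@]1(O)CC(C)=C | intermediate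
20 | (4S,6R,7R,7aS)-7-allyl-7-hydroxy-6-methyl-7a-(2-methylallyl)-4-(TBS-oxy)-3-(TBDPS-oxymethyl)-5,6,7,7a-tetrahydro-1-benzofuran-2(4H)-one (C1 hydroxyl, C6 lactone oxygen, C8 silyloxy and C10 methyl all cis) | C=CC[C@@]1(O)[C@H](C)C[C@H](O[Si](C)(C)C(C)(C)C)C2=C(CO[Si](c3ccccc3)(c3ccccc3)C(C)(C)C)C(=O)O[C@]12CC(C)=C | intermediate
21 | cadinane-type tricyclic lactone: ring A cyclohexene (C3=C4, methyl on C4) cis-fused to ring B at C1 (OH) and C6 (lactone O), butenolide on C6/C7, C8–OTBS, C10–Me, C13–OTBDPS | C[C@@H]1C[C@H](O[Si](C)(C)C(C)(C)C)C2=C(CO[Si](c3ccccc3)(c3ccccc3)C(C)(C)C)C(=O)O[C@@]23CC(C)=CC[C@@]13O | intermediate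
22 | ring A 1,3-diene of 21 (C1=C2 and C3=C4) | C[C@@H]1C[C@H](O[Si](C)(C)C(C)(C)C)C2=C(CO[Si](c3ccccc3)(c3ccccc3)C(C)(C)C)C(=O)O[C@@]23CC(C)=CC=C13 | intermediate
23 | C1/C4 endoperoxide of 22 with C2=C3, peroxide anti to the C10 methyl and the C6–O bond (not isolated) | C[C@@H]1C[C@H](O[Si](C)(C)C(C)(C)C)C2=C(CO[Si](c3ccccc3)(c3ccccc3)C(C)(C)C)C(=O)O[C@@]23C[C@]4(C)C=C[C@]13OO4 | intermediate
24 | saturated C1/C4 endoperoxide (1,2-dioxane across ring A), C8–OTBS, C13–OTBDPS | C[C@@H]1C[C@H](O[Si](C)(C)C(C)(C)C)C2=C(CO[Si](c3ccccc3)(c3ccccc3)C(C)(C)C)C(=O)O[C@@]23C[C@]4(C)CC[C@]13OO4 | intermediate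
25 | saturated endoperoxide diol (C8–OH, C13–OH) | C[C@@H]1C[C@H](O)C2=C(CO)C(=O)O[C@@]23C[C@]4(C)CC[C@]13OO4 | intermediate
26 | saturated endoperoxide 13-acetate (C8–OH) | C[C@@H]1C[C@H](O)C2=C(COC(C)=O)C(=O)O[C@@]23C[C@]4(C)CC[C@]13OO4 | intermediate
27 | (TBS-oxy)acetaldehyde | O=CCO[Si](C)(C)C(C)(C)C | starting material
28 | ethyl 2-(triphenyl-λ5-phosphanylidene)propanoate | CCOC(=O)C(C)=P(c1ccccc1)(c1ccccc1)c1ccccc1 | starting material
29 | ethyl (2E)-2-methyl-4-(TBS-oxy)but-2-enoate | CCOC(=O)/C(C)=C/CO[Si](C)(C)C(C)(C)C | intermediate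
30 | (2E)-2-methyl-4-(TBS-oxy)but-2-enoic acid | OC(=O)/C(C)=C/CO[Si](C)(C)C(C)(C)C | intermediate
31 | saturated endoperoxide 13-acetate 8-[(2E)-2-methyl-4-(TBS-oxy)but-2-enoate] | C[C@@H]1C[C@H](OC(=O)/C(C)=C/CO[Si](C)(C)C(C)(C)C)C2=C(COC(C)=O)C(=O)O[C@@]23C[C@]4(C)CC[C@]13OO4 | intermediate
32 | ten-membered keto alcohol: C1 ketone, C4 tertiary alcohol, C5=C6 enol lactone (open form of 33; not isolated) | CC(=O)OCC1=C2/C(=C\[C@@](C)(O)CCC(=O)[C@H](C)C[C@@H]2OC(=O)/C(C)=C/CO[Si](C)(C)C(C)(C)C)OC1=O | intermediate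
33 | side-chain O-TBS ether of the target (1,4-epoxy-1-hydroxy hemiketal, 13-acetate) | CC(=O)OCC1=C2/C(=C\[C@]3(C)CC[C@@](O)(O3)[C@H](C)C[C@@H]2OC(=O)/C(C)=C/CO[Si](C)(C)C(C)(C)C)OC1=O | intermediate
34 | CNP0154520.2: (1R,4S,8S,10R)-13-acetoxy-1,4-epoxy-1-hydroxy-8-[(2E)-4-hydroxy-2-methylbut-2-enoyloxy]germacra-5,7(11)-dien-12,6-olide | CC(=O)OCC1=C2/C(=C\[C@]3(C)CC[C@@](O)(O3)[C@H](C)C[C@@H]2OC(=O)/C(C)=C/CO)OC1=O | target

**Step count and risks**

Total step count: 20. Longest linear sequence: 18 steps (steps 1 to 15 and 18 to 20; steps 16 and 17 make the side-chain acid).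

Steps most likely to fail:

Step 19 (proposed new method). The radical cascade may lose chemoselectivity: the alkoxy radical may form on the C4 oxygen, or the C6 radical may be trapped by solvent instead of being oxidised to the alkene. Fallback with known reactions, setting out from 31 and coming back at 33: Zn/AcOH at 0 °C reduces the O–O bond to the cis-1,4-diol F1. DBU (cat.) in MeCN then opens ring B by vinylogous retro-aldol cleavage of C1–C6 (the leaving carbanion is the butenolide dienolate); protonation at C6 and transannular hemiketalisation give the 5,6-dihydro hemiketal F2. Wohl–Ziegler bromination at the doubly activated C6 (NBS, AIBN, PhCF3, 80 °C) gives the γ-bromobutenolide F3, and Et3N eliminates HBr to the C5=C6 enol lactone 33.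

Step 10. Addition to the C6 ketone may occur on the wrong face (trans arms, which cannot undergo metathesis), or the reagent may attack the lactone carbonyl. Fallback from 17 back to 20, with electrophilic instead of nucleophilic activation of C6: acetylation of the hemiketal hydroxyl (Ac2O, pyridine) gives the γ-acetoxybutenolide F4. BF3·OEt2 and trimethyl(2-methylallyl)silane at −78 °C (Hosomi–Sakurai allylation of the acyloxycarbenium ion, attack anti to the axial C1 oxygen) then give 20.

Step 8. Facial selectivity of the allyl Grignard addition may be poor, since allylmagnesium reagents react through a compact cyclic transition state. Fallback from 13 back to 15: Corey–Chaykovsky reaction with dimethylsulfoxonium methylide (Me3S(O)I, NaH, DMSO) gives the spiro-epoxide F5 under thermodynamic control (CH2 equatorial and trans to the methyl, oxygen cis to it). Opening at the CH2 terminus with CH2=CHMgBr and CuI (cat.) at −40 °C then gives the homoallylic alcohol 15.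

**Further compounds**

F1 | step 19 | cis-1,4-diol from O–O reduction of 31 (C1–OH and C4–OH on the face of the former peroxide) | C[C@@H]1C[C@H](OC(=O)/C(C)=C/CO[Si](C)(C)C(C)(C)C)C2=C(COC(C)=O)C(=O)O[C@@]23C[C@@](C)(O)CC[C@]13O
F2 | step 19 | 5,6-dihydro analogue of 33 (C5H2, C6–H butenolide, hemiketal oxolane in place; either C6 epimer) | CC(=O)OCC1=C2C(C[C@]3(C)CC[C@@](O)(O3)[C@H](C)C[C@@H]2OC(=O)/C(C)=C/CO[Si](C)(C)C(C)(C)C)OC1=O
F3 | step 19 | 6-bromo derivative of F2 (γ-bromobutenolide) | CC(=O)OCC1=C2C(Br)(C[C@]3(C)CC[C@@](O)(O3)[C@H](C)C[C@@H]2OC(=O)/C(C)=C/CO[Si](C)(C)C(C)(C)C)OC1=O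
F4 | step 10 | γ-acetoxybutenolide from 17 (acetate on the C6 hemiketal oxygen) | C=CC[C@@]1(O)[C@H](C)C[C@H](O[Si](C)(C)C(C)(C)C)C2=C(CO[Si](c3ccccc3)(c3ccccc3)C(C)(C)C)C(=O)OC12OC(C)=O
F5 | step 8 | spiro-epoxide of ketone 13 at C1 (oxygen cis to the C10 methyl) | C1O[C@@]12[C@H](C)C[C@H](O[Si](C)(C)C(C)(C)C)c3c(CO[Si](c4ccccc4)(c4ccccc4)C(C)(C)C)coc23
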